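At 40 °C, after 6.0 h, I wanted to know how much target Thursday's flask held, and whether any option was worth taking.

| flask | starting material | coupling partner | rival reagent | temperature | remark | time |
|---|---|---|---|---|---|---|
| Thursday's | 0.050 M | 0.075 M | 0.075 M | 40 °C | the very flask that is asked about, followed so far |  |
| Monday's | 0.075 M | 0.075 M | 0.075 M | 35 °C | run made earlier |  |
| flask | 0.050 M | 0.0750 M | 0.0750 M | 40 °C |  | 6.0 h |

- Thursday's (time / h: target / %): 0.500: 42.5; 1.00: 50.2; 2.50: 52.0; 6.00: 52.6
- Monday's (time / min: target / %): 6.00: 12.0; 12.0: 18.9; 30.0: 33.9; 80.0: 45.4

(readings scatter by 0.5 percentage points)

- dusk: at 6.0 h take out 90% of the target then present, then wait 2.0 h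
- dawn: at 6.0 h add coupling partner, 100% of the amount charged, then wait 2.0 h
- noon: change nothing and wait 2.0 h more
- autumn: at 6.0 h raise the temperature by 15 K, then wait 2.0 h

- target taken out counts as made
- steps thought possible: starting material + coupling partner -> target; starting material + rival reagent -> side product; rival reagent -> decomposed reagent
- additions bring no volume worth counting

1. target, in percent of the starting material first charged, at 6.0 h
2. what to do for the largest gain in target; "none" if nothing gains more than 2 percentage points (dusk / dawn / noon / autumn / none)
3. target present, with what was taken out counted in, in percent of the starting material first charged, after dawn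
4. target present, with what was taken out counted in, in percent of the starting material first charged, after noon

I worked with the fraction left. Thursday's last readings, at 2.50 h and 6.00 h, differed by 0.6 percentage points, with a scatter of 0.5 points per reading. So I took their mean, 52.3%, as the plateau. If the share going to target stays constant, the fraction of starting material left is one minus reading over plateau. In Thursday's run the readings put it at 18.7% at 0.500 h and 4.02% at 1.00 h, a decay read as 3.08 h⁻¹.

Monday's run looks nearly the same, with equal [coupling partner] and [rival reagent], but it ran at 35 °C with 0.075 M of starting material, and its last reading was 45.4%. If I assumed the same plateau for Monday's run, its fraction left went from 35.2% at 30.0 min to 13.2% at 80.0 min. That is a decay of 1.18 h⁻¹, slower than Thursday's. I therefore read Monday's last reading as that of an unfinished run. Reckoned at a constant decay of that size, the stretch of Thursday's flask from 1.00 h to 6.0 h came to 22.2 half-lives, a rough count.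

So I treated Thursday's plateau as the outcome of a competition. Two listed steps consume starting material. If each is first order in it, [starting material] cancels from their ratio. I defined the split, a selectivity factor, as the plateau odds of target to side product divided by the charge ratio [coupling partner]/[rival reagent]: 1.10. I committed to 52.3% at 6.0 h, with no option gaining more than 2 points.

The forecast gave 52.6% now, 52.7% after dawn, 52.7% after noon and none as the best choice, saying “The listed steps are irreversible, so removing target does nothing”.

The flask gave 52.3%, 52.3% after dawn, 52.3% after noon, and none as the best choice.

    starting material + coupling partner → target (k = 29.0 L mol⁻¹ h⁻¹, Ea = 75.0 kJ mol⁻¹)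
    starting material + rival reagent → side product (k = 27.0 L mol⁻¹ h⁻¹, Ea = 69.0 kJ mol⁻¹)
    rival reagent → decomposed reagent (k = 0.110 h⁻¹, Ea = 113 kJ mol⁻¹)
    (constants at 40 °C)

Monday's run, with only its time changed to this flask's, comes to 51.3%. At 6.00 h, dawn would put 65.2% plus 100% of the partner's charge against 34.7% of the rival's. In this flask the split then gives odds of 5.22 on any starting material still free. The free starting material was 0%, and dawn gained 0 points.

For a flask like this one with 0.13 M of coupling partner, the split gave odds of 1.90, so 65.5% target. The computed flask gives 65.3%.

Readings and results are calculated from invented constants; the scatter is artificial.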